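**Assumption:** the target (6,7-dimethoxy-2-(2,3,4-trimethoxyphenyl)chromen-4-one) has no stereocentre, so there is no enantiomer to select; the only stereo-element in the route is the E alkene of intermediate 4.

**Retrosynthetic overview**
- The target is a 6,7,2',3',4'-pentamethoxyflavone; both benzene rings are bought with all five OMe groups in place.
- Disconnect the O1–C2 bond and the C2=C3 unsaturation: this leads back to 2'-hydroxychalcone 4 (oxidative cyclisation).
- Disconnect the chalcone Cα=Cβ bond: this gives acetophenone 1 and aldehyde 2 (Claisen–Schmidt).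
- Ring order: only the pyranone ring is formed, in the last step.

**Route**

Step 1
Reactants: 1 1-(2-hydroxy-4,5-dimethoxyphenyl)ethanone; 2 2,3,4-trimethoxybenzaldehyde
Product: 4 (E)-2'-hydroxy-2,3,4,4',5'-pentamethoxychalcone, via aldol adduct 3 (not isolated)
Conditions: KOH (50% aq, 5 equiv), EtOH, 0 °C → rt, 24–48 h; then 2 M HCl to pH 3, filter
Reagents that add atoms: none
Why: Claisen–Schmidt (crossed aldol) condensation, in which the enolate of 1 adds to the non-enolisable aldehyde 2 and the β-hydroxy ketone loses water by E1cB to give the conjugated, thermodynamically favoured E enone; no stereocentre remains.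

Step 2
Reactants: 4 (E)-2'-hydroxy-2,3,4,4',5'-pentamethoxychalcone
Product: 6 6,7-dimethoxy-2-(2,3,4-trimethoxyphenyl)-4H-chromen-4-one, via flavanone 5 (not isolated)
Conditions: I2 (10 mol%), DMSO, 130 °C, 2–4 h; aq Na2S2O3 work-up
Reagents that add atoms: none
Why: Iodine-catalysed oxidative cyclisation of a 2'-hydroxychalcone, in which 6-endo oxa-Michael closure gives the flavanone and iodine then dehydrogenates C2–C3 to the aromatic γ-pyrone, with DMSO as terminal oxidant regenerating I2; the transient C2 stereocentre is destroyed, so the product is achiral.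

**Compound list**
1 | 1-(2-hydroxy-4,5-dimethoxyphenyl)ethanone (2'-hydroxy-4',5'-dimethoxyacetophenone) | CC(=O)c1cc(OC)c(OC)cc1O | starting material
2 | 2,3,4-trimethoxybenzaldehyde | COc1ccc(C=O)c(OC)c1OC | starting material
3 | 3-hydroxy-1-(2-hydroxy-4,5-dimethoxyphenyl)-3-(2,3,4-trimethoxyphenyl)propan-1-one (racemic, not isolated) | COc1ccc(C(O)CC(=O)c2cc(OC)c(OC)cc2O)c(OC)c1OC | intermediate
4 | (E)-1-(2-hydroxy-4,5-dimethoxyphenyl)-3-(2,3,4-trimethoxyphenyl)prop-2-en-1-one | COc1ccc(/C=C/C(=O)c2cc(OC)c(OC)cc2O)c(OC)c1OC | intermediate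
5 | 6,7-dimethoxy-2-(2,3,4-trimethoxyphenyl)chroman-4-one (racemic flavanone, not isolated) | COc1cc2OC(c3ccc(OC)c(OC)c3OC)CC(=O)c2cc1OC | intermediate
6 | 6,7-dimethoxy-2-(2,3,4-trimethoxyphenyl)-4H-chromen-4-one | COc1cc2oc(-c3ccc(OC)c(OC)c3OC)cc(=O)c2cc1OC | target

**Total step count:** 2
**Longest linear sequence:** 2

**Steps most likely to fail**

The route has only two steps, so only two can be ranked.

1. Step 2 (most at risk). Possible problems are 5-exo closure to the aurone, ring iodination of the electron-rich arenes, or a stall at the flavanone. The fallback sets out from 4 and comes back at 6. It separates ring closure from oxidation and replaces the halogen redox manifold by hydride abstraction. Chalcone 4 is isomerised with NaOAc in refluxing EtOH/H2O to the flavanone 6,7-dimethoxy-2-(2,3,4-trimethoxyphenyl)chroman-4-one 5, which is now isolated. It is then dehydrogenated with DDQ (1.5–2 equiv) in refluxing dioxane to give 6. No compound outside the list is made.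

2. Step 1. Possible problems are a sluggish condensation of the ortho-substituted, electron-rich aldehyde, a competing Cannizzaro reaction, or a chalcone/flavanone mixture that is hard to purify. The fallback sets out from 1 and comes back at 6, replacing the aldol C=C construction by a Baker–Venkataraman C-acylation. Phenol 1 is O-acylated with commercial 2,3,4-trimethoxybenzoyl chloride (COc1ccc(C(Cl)=O)c(OC)c1OC) in pyridine with catalytic DMAP, 0 °C → rt, to give the aryl ester 2-acetyl-4,5-dimethoxyphenyl 2,3,4-trimethoxybenzoate F1. Powdered KOH in pyridine at 50 °C moves the aroyl group from O to the acetyl carbon, giving the 1,3-diketone 1-(2-hydroxy-4,5-dimethoxyphenyl)-3-(2,3,4-trimethoxyphenyl)propane-1,3-dione F2. Cyclodehydration with catalytic H2SO4 in AcOH at 100 °C closes the pyranone and gives 6 directly, so no oxidation step is needed.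

**Further compounds**
F1 | step 1 | 2-acetyl-4,5-dimethoxyphenyl 2,3,4-trimethoxybenzoate | CC(=O)c1cc(OC)c(OC)cc1OC(=O)c1ccc(OC)c(OC)c1OC
F2 | step 1 | 1-(2-hydroxy-4,5-dimethoxyphenyl)-3-(2,3,4-trimethoxyphenyl)propane-1,3-dione | COc1ccc(C(=O)CC(=O)c2cc(OC)c(OC)cc2O)c(OC)c1OC
F0 | step 2 | none | none
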